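The route rests on disconnecting the C1–O and C6–O bonds to a C1=C6 alkene in a cyclohexa-1,3-diene made by enzymatic dearomatisation of methyl benzoate (C1 = tertiary carbinol carbon bearing C7H2OBz, C2/C3 = CHOAc/CHOBz, C4=C5 = alkene, C6 = allylic CHOAc). In the target's cyclohexene ring, C1–OH is cis to C2–O and trans to C6–OAc: the imprint of a C1–C6 oxirane, syn to C2–O, opened at C6. One vanadium-templated oxygen transfer, steered by the free C2 hydroxyl, closes that oxirane and sets C1 and C6 together. Its precursor is a dienol with C2–OH free, C3–OH silylated and C7 benzoylated; C3 is inverted last.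

Key step: step 5

Remarks on the chemistry
- The locants C1–C7 defined above are used for every compound. β is the ring face that carries the C2 oxygen and α is the other face.
- The target is (1R,2S,3R,6S): C1–OH β, C2–OAc β, C3–OBz α, C6–OAc α. Dienol 9 and epoxide 11 were checked against this assignment and need no correction. C2–O is β as the enzyme leaves it. C3–O is β in 9 and 11 and has to be inverted.
- In 9 the C2 hydroxyl is the only free hydroxyl, so vanadium has a single anchor. The C3 silyl ether is the only protecting group of the route.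
- Assumption: toluene dioxygenase in the recombinant strain oxidises methyl benzoate at its 2,3-bond with the same facial sense as toluene, giving the (5S,6R)-diol. The reducing equivalents come from glucose through the cell's own cofactor cycle, which is treated as a catalyst.

Step 1
Reactants: 1 methyl benzoate; 2 dioxygen (air)
Product: 3 methyl (5S,6R)-5,6-dihydroxycyclohexa-1,3-diene-1-carboxylate (cis-diol; the carbinol next to the ester carbon is the future C2 and the other the future C3)
Conditions: E. coli JM109(pDTG601A) whole cells expressing toluene dioxygenase, glucose feed, air, pH 7 phosphate buffer, 30 °C; EtOAc extraction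
Reagents that add atoms: dioxygen, O=O
Why: Enzymatic arene cis-dihydroxylation by toluene dioxygenase adds both oxygen atoms of O2 to the 2,3-bond of the monosubstituted arene from one face, the active site setting both carbinol centres as (5S,6R) with the same sense as for toluene, so that the future C2–O already has its final configuration.

Step 2
Reactants: 3 methyl (5S,6R)-5,6-dihydroxycyclohexa-1,3-diene-1-carboxylate; 4 tert-butyldimethylsilyl chloride
Product: 5 methyl (5S,6R)-5-(tert-butyldimethylsilyloxy)-6-hydroxycyclohexa-1,3-diene-1-carboxylate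
Conditions: TBSCl (1.05 equiv), imidazole, DMF, −20 → 0 °C
Reagents that add atoms: tert-butyldimethylsilyl chloride, CC(C)(C)[Si](C)(C)Cl
Why: Regioselective silyl ether formation: the C3 hydroxyl is the less hindered one, whereas the C2 hydroxyl is flanked by the ester-bearing sp2 carbon and hydrogen-bonded to the ester carbonyl, so one equivalent of the bulky chlorosilane at low temperature should silylate C3–OH only; no stereocentre is touched.

Step 3
Reactants: 5 methyl (5S,6R)-5-(tert-butyldimethylsilyloxy)-6-hydroxycyclohexa-1,3-diene-1-carboxylate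
Product: 7 (1R,6S)-6-(tert-butyldimethylsilyloxy)-2-(hydroxymethyl)cyclohexa-2,4-dien-1-ol, via dienal 6 (not isolated)
Conditions: iBu2AlH (3.5 equiv), CH2Cl2, −78 → −40 °C; aq. KNaC4H4O6 (Rochelle salt) work-up
Reagents that add atoms: none
Why: DIBAL-H reduction of a conjugated ester proceeds by 1,2-hydride addition through the dienal to the primary allylic alcohol without touching the diene or the silyl ether, one extra equivalent being consumed by the free C2 hydroxyl, and the neutral tartrate work-up avoids acid-induced dehydration to an arene.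

Step 4
Reactants: 7 (1R,6S)-6-(tert-butyldimethylsilyloxy)-2-(hydroxymethyl)cyclohexa-2,4-dien-1-ol; 8 benzoyl chloride
Product: 9 [(5S,6R)-5-(tert-butyldimethylsilyloxy)-6-hydroxycyclohexa-1,3-dien-1-yl]methyl benzoate (C2–OH free; C3–OTBS; C7–OBz)
Conditions: BzCl (1.05 equiv), 2,4,6-collidine, CH2Cl2, −78 → −20 °C
Reagents that add atoms: benzoyl chloride, O=C(Cl)c1ccccc1
Why: Chemoselective esterification with an acyl chloride and a hindered pyridine base at low temperature acylates the unhindered primary C7 hydroxyl much faster than the secondary C2 hydroxyl, which is flanked by C1 and the cis silyl ether; no stereocentre is touched.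

Step 5
Reactants: 9 [(5S,6R)-5-(tert-butyldimethylsilyloxy)-6-hydroxycyclohexa-1,3-dien-1-yl]methyl benzoate; 10 tert-butyl hydroperoxide
Product: 11 [(1S,2S,3S,6R)-3-(tert-butyldimethylsilyloxy)-2-hydroxy-7-oxabicyclo[4.1.0]hept-4-en-1-yl]methyl benzoate (C1–C6 oxirane on the β face; C4=C5 retained)
Conditions: VO(acac)2 (5 mol %), t-BuOOH (1.2 equiv, in decane), CH2Cl2, 0 °C → rt; aq. Na2S2O3 quench
Reagents that add atoms: tert-butyl hydroperoxide, CC(C)(C)OO
Why: The C2 hydroxyl exchanges onto the pentavalent vanadium alkylperoxo species formed from VO(acac)2 and the hydroperoxide, and the bound peroxide oxygen is passed intramolecularly to the adjacent C1=C6 π-bond, which is the hydroxyl-directed vanadium-catalysed epoxidation of cyclic allylic alcohols. The oxirane closes by a concerted, suprafacial [2+1] oxygen-atom transfer that forms C1–O and C6–O together, so it is not a stepwise exo or endo cyclisation. Both new stereocentres, C1 and C6, are controlled by the C2 carbinol centre: the vanadate ester reaches only the β face, and the cis-fused three-membered ring ties the configuration of C6 to that of C1. The step needs site selectivity for C1=C6 over C4=C5 and β-face selectivity; the first is secured because only C1=C6 is allylic to the bound oxygen and is the trisubstituted, more electron-rich alkene, while C4=C5 is merely homoallylic and flanked by the silyl ether. The second is secured because allylic 1,2-strain with C7 holds the C2–O bond pseudoaxial, the geometry that vanadium delivery prefers, and a small excess of oxidant at 0 °C limits carbinol oxidation and a second epoxidation.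

Step 6
Reactants: 11 [(1S,2S,3S,6R)-3-(tert-butyldimethylsilyloxy)-2-hydroxy-7-oxabicyclo[4.1.0]hept-4-en-1-yl]methyl benzoate; 12 acetic acid
Product: 13 [(1S,2S,3S,6S)-6-acetoxy-3-(tert-butyldimethylsilyloxy)-1,2-dihydroxycyclohex-4-en-1-yl]methyl benzoate (C1–OH β; C2–OH β; C3–OTBS β; C6–OAc α)
Conditions: Ti(OiPr)4 (1.5 equiv), AcOH (3 equiv), CH2Cl2, 0 °C → rt; aq. tartaric acid work-up
Reagents that add atoms: acetic acid, CC(=O)O
Why: Titanium-alkoxide-mediated opening of a 2,3-epoxy alcohol by a carboxylic acid: the C2 alkoxide and the oxirane oxygen chelate titanium, and acetate attacks the remote, secondary and allylic C6 in SN2 fashion from the α face (inversion at C6, C1 untouched), whereas C1 is tertiary and deactivated by the C2–O and C7–O bonds, which gives the trans pair C1–OH β and C6–OAc α.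

Step 7
Reactants: 13 [(1S,2S,3S,6S)-6-acetoxy-3-(tert-butyldimethylsilyloxy)-1,2-dihydroxycyclohex-4-en-1-yl]methyl benzoate; 14 acetic anhydride
Product: 15 [(1R,2S,3S,6S)-2,6-diacetoxy-3-(tert-butyldimethylsilyloxy)-1-hydroxycyclohex-4-en-1-yl]methyl benzoate (the C1 descriptor changes only because the ranking of C2 and C6 changes)
Conditions: Ac2O (1.5 equiv), pyridine, DMAP (5 mol %), CH2Cl2, 0 °C
Reagents that add atoms: acetic anhydride, CC(=O)OC(C)=O
Why: DMAP-catalysed acetylation with Ac2O esterifies the secondary C2 hydroxyl while the tertiary C1 hydroxyl, flanked by three substituted carbons, stays free under these mild conditions; no stereocentre is touched.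

Step 8
Reactants: 15 [(1R,2S,3S,6S)-2,6-diacetoxy-3-(tert-butyldimethylsilyloxy)-1-hydroxycyclohex-4-en-1-yl]methyl benzoate
Product: 16 [(1R,2S,3S,6S)-2,6-diacetoxy-1,3-dihydroxycyclohex-4-en-1-yl]methyl benzoate (C3–OH β)
Conditions: HF·pyridine, pyridine, THF, 0 °C → rt
Reagents that add atoms: none
Why: Fluoride-driven cleavage of the silyl ether by pyridine-buffered HF (Si–F bond formation) frees C3–OH under slightly acidic conditions, which avoids the base-promoted acetyl migration from C2–O to the cis C3–OH that a basic fluoride source would invite, and leaves the esters and the tertiary alcohol intact.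

Step 9
Reactants: 16 [(1R,2S,3S,6S)-2,6-diacetoxy-1,3-dihydroxycyclohex-4-en-1-yl]methyl benzoate; 17 benzoic acid
Product: 19 [(1R,2S,3R,6S)-2,6-diacetoxy-3-(benzoyloxy)-1-hydroxycyclohex-4-en-1-yl]methyl benzoate, via alkoxyphosphonium benzoate 18 (not isolated)
Conditions: PPh3, DIAD, BzOH (2 equiv each), toluene, 0 °C → rt
Reagents that add atoms: benzoic acid, OC(=O)c1ccccc1
Why: Mitsunobu reaction: the secondary allylic C3 hydroxyl is converted to its alkoxyphosphonium ion and displaced by benzoate in an SN2 step with inversion (3S with β-O becomes 3R with α-O), the tertiary C1 hydroxyl being inert and the cis C2 acetate unable to participate from the rear.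

Compound list
1 | methyl benzoate | COC(=O)c1ccccc1 | starting material
2 | dioxygen | O=O | starting material
3 | methyl (5S,6R)-5,6-dihydroxycyclohexa-1,3-diene-1-carboxylate | O[C@H]1[C@@H](O)C=CC=C1C(=O)OC | intermediate
4 | tert-butyldimethylsilyl chloride | CC(C)(C)[Si](C)(C)Cl | starting material
5 | methyl (5S,6R)-5-(tert-butyldimethylsilyloxy)-6-hydroxycyclohexa-1,3-diene-1-carboxylate | O[C@H]1[C@@H](O[Si](C)(C)C(C)(C)C)C=CC=C1C(=O)OC | intermediate
6 | (5S,6R)-5-(tert-butyldimethylsilyloxy)-6-hydroxycyclohexa-1,3-diene-1-carbaldehyde | O[C@H]1[C@@H](O[Si](C)(C)C(C)(C)C)C=CC=C1C=O | intermediate (not isolated)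
7 | (1R,6S)-6-(tert-butyldimethylsilyloxy)-2-(hydroxymethyl)cyclohexa-2,4-dien-1-ol | O[C@H]1[C@@H](O[Si](C)(C)C(C)(C)C)C=CC=C1CO | intermediate
8 | benzoyl chloride | O=C(Cl)c1ccccc1 | starting material
9 | [(5S,6R)-5-(tert-butyldimethylsilyloxy)-6-hydroxycyclohexa-1,3-dien-1-yl]methyl benzoate | O[C@H]1[C@@H](O[Si](C)(C)C(C)(C)C)C=CC=C1COC(=O)c1ccccc1 | intermediate
10 | tert-butyl hydroperoxide | CC(C)(C)OO | starting material
11 | [(1S,2S,3S,6R)-3-(tert-butyldimethylsilyloxy)-2-hydroxy-7-oxabicyclo[4.1.0]hept-4-en-1-yl]methyl benzoate | O[C@H]1[C@@H](O[Si](C)(C)C(C)(C)C)C=C[C@H]2O[C@@]12COC(=O)c1ccccc1 | intermediate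
12 | acetic acid | CC(=O)O | starting material
13 | [(1S,2S,3S,6S)-6-acetoxy-3-(tert-butyldimethylsilyloxy)-1,2-dihydroxycyclohex-4-en-1-yl]methyl benzoate | CC(=O)O[C@H]1C=C[C@H](O[Si](C)(C)C(C)(C)C)[C@H](O)[C@@]1(O)COC(=O)c1ccccc1 | intermediate
14 | acetic anhydride | CC(=O)OC(C)=O | starting material
15 | [(1R,2S,3S,6S)-2,6-diacetoxy-3-(tert-butyldimethylsilyloxy)-1-hydroxycyclohex-4-en-1-yl]methyl benzoate | CC(=O)O[C@H]1C=C[C@H](O[Si](C)(C)C(C)(C)C)[C@H](OC(C)=O)[C@@]1(O)COC(=O)c1ccccc1 | intermediate
16 | [(1R,2S,3S,6S)-2,6-diacetoxy-1,3-dihydroxycyclohex-4-en-1-yl]methyl benzoate | CC(=O)O[C@H]1C=C[C@H](O)[C@H](OC(C)=O)[C@@]1(O)COC(=O)c1ccccc1 | intermediate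
17 | benzoic acid | OC(=O)c1ccccc1 | starting material
18 | C3 alkoxytriphenylphosphonium benzoate of 16 | CC(=O)O[C@H]1C=C[C@H](O[P+](c2ccccc2)(c2ccccc2)c2ccccc2)[C@H](OC(C)=O)[C@@]1(O)COC(=O)c1ccccc1.[O-]C(=O)c1ccccc1 | intermediate (not isolated)
19 | [(1R,2S,3R,6S)-2,6-diacetoxy-3-(benzoyloxy)-1-hydroxycyclohex-4-en-1-yl]methyl benzoate | CC(=O)O[C@H]1C=C[C@@H](OC(=O)c2ccccc2)[C@H](OC(C)=O)[C@@]1(O)COC(=O)c1ccccc1 | target

Total step count: 9
Longest linear sequence: 9 steps (methyl benzoate to 19)

Steps most likely to fail

Step 5 (key step). The vanadium peroxo species may dehydrogenate the C2 carbinol to a cyclohexadienone that tautomerises to a phenol. Lewis-acid-assisted loss of silanol may rearomatise the ring, or a slow second, homoallylic epoxidation of C4=C5 may follow. The fallback gives up the metal alkoxide template and moves the oxidation one stage earlier. It sets out from diol 7, which is treated with mCPBA in NaHCO3-buffered CH2Cl2 at 0 °C. Hydrogen bonding of the peracid to the pseudoaxial ring hydroxyl (Henbest-type delivery) should direct it to the β face of the C1=C6 alkene, which is more electron-rich here because C7 still carries a free hydroxyl. The primary hydroxyl can assist on either face, so the selectivity rests on the ring hydroxyl. This should give the epoxy diol (1S,2S,3S,6R)-3-(tert-butyldimethylsilyloxy)-1-(hydroxymethyl)-7-oxabicyclo[4.1.0]hept-4-en-2-ol F1. Selective benzoylation of its primary hydroxyl (BzCl, 2,4,6-collidine, CH2Cl2, −78 °C) returns to the route at 11.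

Step 6. Acetate may attack in the conjugate sense at C4 with allylic transposition, C6 may partly ionise with loss of the anti relationship, or the titanium alkoxide may scramble acyl groups between the C7 benzoate, the new C6 acetate and the free C2 hydroxyl. The fallback reverses the order of the two acetate-forming events and uses no metal. It sets out from 11, whose C2 hydroxyl is acetylated first (Ac2O, pyridine, DMAP, 0 °C) to give [(1R,2S,3S,6R)-2-acetoxy-3-(tert-butyldimethylsilyloxy)-7-oxabicyclo[4.1.0]hept-4-en-1-yl]methyl benzoate F2, which has no free hydroxyl next to an ester. Buffered acetolysis (AcOH, NaOAc, 40 °C) should then open the oxirane anti at the allylic C6; the cis C2 acetate cannot reach the rear of C1. This bypasses 13 and returns to the route at 15.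

Step 9. Benzoate may attack C5 with allylic transposition, the alkoxyphosphonium ion may lose the anti C2 hydrogen to give a dienyl acetate, or slow activation of the hindered C3 hydroxyl may leave time for acetyl migration from C2–O to C3–O. The fallback separates activation from displacement. It sets out from 16, which is converted (MsCl, Et3N, CH2Cl2, −20 °C) to the sulfonate [(1R,2S,3S,6S)-2,6-diacetoxy-1-hydroxy-3-(methylsulfonyloxy)cyclohex-4-en-1-yl]methyl benzoate F3; the tertiary hydroxyl should not react. Displacement with CsO2CPh and 18-crown-6 in toluene at 40–60 °C, an SN2 inversion by a caesium carboxylate, returns to the route at 19.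

Further compounds
F1 | step 5 | (1S,2S,3S,6R)-3-(tert-butyldimethylsilyloxy)-1-(hydroxymethyl)-7-oxabicyclo[4.1.0]hept-4-en-2-ol | O[C@H]1[C@@H](O[Si](C)(C)C(C)(C)C)C=C[C@H]2O[C@@]12CO
F2 | step 6 | [(1R,2S,3S,6R)-2-acetoxy-3-(tert-butyldimethylsilyloxy)-7-oxabicyclo[4.1.0]hept-4-en-1-yl]methyl benzoate | CC(=O)O[C@H]1[C@@H](O[Si](C)(C)C(C)(C)C)C=C[C@H]2O[C@@]12COC(=O)c1ccccc1
F3 | step 9 | [(1R,2S,3S,6S)-2,6-diacetoxy-1-hydroxy-3-(methylsulfonyloxy)cyclohex-4-en-1-yl]methyl benzoate | CC(=O)O[C@H]1C=C[C@H](OS(C)(=O)=O)[C@H](OC(C)=O)[C@@]1(O)COC(=O)c1ccccc1
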